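The data are calculated on assumed constants, noise included.

**The constants.** The constants had to be read from the earlier runs, with E as a fraction of its charge.

common to all: G 1.05 equiv
- violet: E 0.20 M; X 0.05 mol%; run made earlier
- ochre: E 0.20 M; X 0.075 mol%; run made earlier
- blue: E 0.40 M; X 0.1 mol%; run made earlier
- flask: E 0.20 M; X 0.1 mol%

| run | time / h | Z / % | E / % |
|---|---|---|---|
| violet | 6.00 | 6.4 | 93.2 |
| violet | 15.0 | 33.1 | 66.4 |
| violet | 20.0 | 52.5 | 47.8 |
| violet | 30.0 | 83.6 | 15.9 |
| violet | 40.0 | 95.7 | 4.0 |
| violet | 50.0 | 98.5 | 1.5 |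
| ochre | 4.00 | 4.8 | 95.7 |
| ochre | 6.00 | 9.5 | 90.6 |
| ochre | 8.00 | 16.0 | 83.3 |
| ochre | 15.0 | 48.6 | 52.3 |
| ochre | 20.0 | 72.2 | 27.6 |
| ochre | 30.0 | 95.6 | 3.9 |
| ochre | 50.0 | 99.9 | 0 |
| blue | 10.0 | 34.7 | 64.9 |
| blue | 20.0 | 92.6 | 6.7 |
| blue | 30.0 | 99.5 | 0.2 |
| blue | 40.0 | 99.6 | 0.6 |
| blue | 50.0 | 99.8 | 0.2 |

(scatter of a reading: 0.3 percentage points)



- factor on the rate of making Z when 10 % of the E are converted if G is charged twice over
- factor on the rate when 10 % of the E are converted if X is charged at 1 mol% instead

**Main step.** I began with turnover alone, all charged X working from the start. That picture made the rate proportional to loading, a factor of 10.0. But violet lost 6.80 % of E in its first 6.00 h, then 19 percentage points between 15.0 h and 20.0 h, so this was an induction period.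

**Slow activation.** I then let active catalyst grow in proportion to time. I defined the ramp time as the elapsed time divided by the root of the logarithm of the inverse fraction of E left, scaled to the flask's loading by the root of the loading ratio. It is the time at which that logarithm reaches one. Violet at 20.0 h gave 16.5 h, which put 10 % conversion in the flask at 5.34 h. I put that answer back in and read ochre at the nearest time, 6.00 h. This gave the ramp time 16.5 h and a time of 5.37 h. That is the time to watch. There the rate is 0.848 d⁻¹ of the charge. Loading enters the ramp time as its inverse root, so the factor fell to 3.16.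

**Adding G.** Violet's ramp time, at violet's own loading, read 23.3 h at 20.0 h and 22.3 h at 40.0 h, shorter although G had fallen with E and Z stood at 95.7 %. So I took G as zero order in turnover, though E and G always fell together.

**The forecast.** It gave 1 for doubled G and 3.2 for the loading, holding that “Conversion is therefore a function of t√X”. My own factor of 3.16 rounds to its figure.

**Flask result.** The flask gave 1.01 for doubled G and 3.40 for 1 mol%. It reached 10 % conversion at 0.217 d, and X still stood at 72.3 % of the catalyst charged at 0.250 d.

    E + D ⇌ J (K = 8.20 M⁻¹, k = 3.00 M⁻¹ s⁻¹)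
    G + J → L (k = 16.0 M⁻¹ s⁻¹)
    L ⇌ D + Z (K = 0.190 M, k = 0.0470 s⁻¹)
    D ⇌ Q (K = 1.10, k = 4.90 × 10⁻⁵ s⁻¹)
    X → D (k = 1.50 × 10⁻⁵ s⁻¹)

The flask's rate at that conversion was 0.860 d⁻¹ of the charge, beside the 0.848 d⁻¹ reckoned from the ramp time. At 1 mol% the ramp time of 16.5 h, scaled by the root of the loading ratio, puts 10 % conversion at 1.70 h with a rate of 2.68 d⁻¹, and the flask's factor makes that rate 2.93 d⁻¹.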